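Ring B is disconnected at C1'–C2' and C5'–C6'. It is a benzene ring joined to C2 through C1' and oxygenated at the neighbouring carbons C3' and C4', so an ethynyl group on C2 (future C1' and C6') and a butadiene oxygenated on both inner carbons (C2' to C5') rebuild it, the twofold symmetry of the diene making its orientation irrelevant. One cobalt-catalysed alkyne–diene [4+2] cycloaddition closes the whole carbocycle of ring B; dehydrogenation then gives the catechol. The precursor is the (2S)-2-ethynylchroman-4-one that already carries the 6-(1,1-dimethylallyl) group and two MOM ethers, its stereocentre set by copper-catalysed asymmetric alkynylation of the chromone.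

Key step: step 8

Remark: 5,7-dihydroxychromone is taken as the commercial building block for rings A and C, and the diene is used as its bis(triethylsilyl) ether instead of the bis(trimethylsilyl) ether, so that the cycloadduct and the catechol ether survive handling and still fall in the final acid step.

Step 1
Reactants: 1 5,7-dihydroxy-4H-chromen-4-one
Product: 2 5-hydroxy-7-(methoxymethoxy)-4H-chromen-4-one
Conditions: MOMCl (1.1 equiv), iPr2NEt (1.5 equiv), DMF, 0 °C to rt
Reagents that add atoms: chloromethyl methyl ether (MOMCl), COCCl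
Why: Williamson-type O-alkylation that should take only the C7 hydroxyl, the more acidic and unchelated phenol, because the C5 hydroxyl is held in a hydrogen bond to the C4 carbonyl.

Step 2
Reactants: 2 5-hydroxy-7-(methoxymethoxy)-4H-chromen-4-one; 3 3-methylbut-2-enyl bromide
Product: 4 7-(methoxymethoxy)-5-[(3-methylbut-2-en-1-yl)oxy]-4H-chromen-4-one
Conditions: K2CO3 (2 equiv), DMF, 50 °C
Reagents that add atoms: none
Why: Williamson ether synthesis in which carbonate in a dipolar aprotic solvent breaks the chelate and the only remaining phenoxide displaces the primary allylic bromide at oxygen.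

Step 3
Reactants: 4 7-(methoxymethoxy)-5-[(3-methylbut-2-en-1-yl)oxy]-4H-chromen-4-one
Product: 5 5-hydroxy-7-(methoxymethoxy)-6-(2-methylbut-3-en-2-yl)-4H-chromen-4-one
Conditions: Eu(fod)3 (10 mol%), CHCl3, 60 °C, sealed tube
Reagents that add atoms: none
Why: Aromatic Claisen rearrangement, accelerated by the trivalent europium chelate between O5 and the C4 carbonyl, in which the [3,3] shift can only end at C6 (C4a bears no hydrogen) and places the tertiary allyl carbon there with allylic transposition before enolisation restores the chelated phenol; the moderate temperature is chosen to stop before a further shift to C8.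

Step 4
Reactants: 5 5-hydroxy-7-(methoxymethoxy)-6-(2-methylbut-3-en-2-yl)-4H-chromen-4-one
Product: 6 5,7-bis(methoxymethoxy)-6-(2-methylbut-3-en-2-yl)-4H-chromen-4-one
Conditions: NaH (1.5 equiv), MOMCl (1.5 equiv), THF/DMF, 0 °C to rt
Reagents that add atoms: chloromethyl methyl ether (MOMCl), COCCl
Why: Irreversible deprotonation frees the crowded, chelated C5 phenol as its sodium salt, which should be O-alkylated by the small and highly reactive chloromethyl ether (Williamson-type alkylation), the chromone having no other acidic site.

Step 5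
Reactants: 6 5,7-bis(methoxymethoxy)-6-(2-methylbut-3-en-2-yl)-4H-chromen-4-one; 7 ethynyltrimethylsilane
Product: 10 (2S)-5,7-bis(methoxymethoxy)-6-(2-methylbut-3-en-2-yl)-2-[(trimethylsilyl)ethynyl]chroman-4-one, via 4-silyloxybenzopyrylium triflate 8 (not isolated), via silyl enol ether 9 (not isolated)
Conditions: TBSOTf (1.1 equiv), toluene, 40 °C; then CuI (10 mol%), Ph-BOX (12 mol%, enantiomer giving 10), iPr2NEt (1.5 equiv), 7 (1.5 equiv), −78 to −40 °C; then 1 M aq. HCl/THF, 0 °C, brief
Reagents that add atoms: none
Why: Known copper-catalysed enantioselective conjugate alkynylation of chromones, in which O-silylation of the C4 carbonyl gives a 4-silyloxybenzopyrylium ion that is attacked at C2 by a copper acetylide held in the chiral bis(oxazoline) pocket, so that the C2 stereocentre is set under catalyst control by delivery to the Re face (the sense being checked in a pilot run), and cold dilute acid then hydrolyses the silyl enol ether while the MOM acetals, exposed to only a slight excess of the bulky silyl triflate, should stay in place.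

Step 6
Reactants: 10 (2S)-5,7-bis(methoxymethoxy)-6-(2-methylbut-3-en-2-yl)-2-[(trimethylsilyl)ethynyl]chroman-4-one
Product: 11 (2S)-2-ethynyl-5,7-bis(methoxymethoxy)-6-(2-methylbut-3-en-2-yl)chroman-4-one
Conditions: AgNO3 (10 mol%), acetone/H2O (4:1), rt, dark
Reagents that add atoms: none
Why: Silver-catalysed protodesilylation of a 1-silylalkyne, in which the silver ion activates the C(sp)–Si bond towards water under neutral conditions, so that no enolate forms and the C2 centre cannot be lost by retro-oxa-Michael ring opening.

Step 7
Reactants: 12 butane-2,3-dione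
Product: 13 2,3-bis(triethylsilyloxy)buta-1,3-diene
Conditions: TESOTf (2.2 equiv), Et3N (3 equiv), CH2Cl2, 0 °C to rt; Kugelrohr distillation
Reagents that add atoms: triethylsilyl trifluoromethanesulfonate (TESOTf), CC[Si](CC)(CC)OS(=O)(=O)C(F)(F)F
Why: Soft enolisation of both carbonyl groups by a silyl triflate and a tertiary amine (silyl enol ether formation) should give the 2,3-bis(silyloxy)diene, triethylsilyl being sturdier than trimethylsilyl yet still acid-labile.

Step 8
Reactants: 11 (2S)-2-ethynyl-5,7-bis(methoxymethoxy)-6-(2-methylbut-3-en-2-yl)chroman-4-one; 13 2,3-bis(triethylsilyloxy)buta-1,3-diene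
Product: 14 (2S)-2-[4,5-bis(triethylsilyloxy)cyclohexa-1,4-dien-1-yl]-5,7-bis(methoxymethoxy)-6-(2-methylbut-3-en-2-yl)chroman-4-one
Conditions: CoBr2(dppe) (10 mol%), Zn powder (20 mol%), ZnI2 (20 mol%), 13 (2 equiv), CH2Cl2, rt; filtration through Et3N-deactivated silica
Reagents that add atoms: none
Why: Zinc reduces CoBr2(dppe) to a monovalent cobalt–dppe species that ZnI2 renders cationic; it binds the s-cis diene and the alkyne, couples a diene terminus to an alkyne carbon to give an allyl–vinyl cobaltacycle, and reductive elimination forms the second bond (C1'–C2' and C5'–C6' in all) and releases the catalyst. The closest known reaction is the cobalt-catalysed neutral [4+2] cycloaddition of terminal alkynes with 2-silyloxy- and 2,3-disubstituted butadienes, a union that a thermal Diels–Alder reaction of two electron-rich partners would not achieve. The six-membered carbocycle of ring B closes by intermolecular [4+2] annulation, its last bond arising by reductive elimination at cobalt. No stereocentre is created, and C2 should remain intact because the medium contains no base. The step needs chemoselectivity for the alkyne over the vinyl group, which is secured by the stronger binding of alkynes to cobalt and by the quaternary carbon that shields the vinyl group. The symmetric diene removes any regiochemical question.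

Step 9
Reactants: 14 (2S)-2-[4,5-bis(triethylsilyloxy)cyclohexa-1,4-dien-1-yl]-5,7-bis(methoxymethoxy)-6-(2-methylbut-3-en-2-yl)chroman-4-one
Product: 15 (2S)-2-[3,4-bis(triethylsilyloxy)phenyl]-5,7-bis(methoxymethoxy)-6-(2-methylbut-3-en-2-yl)chroman-4-one
Conditions: DDQ (1.05 equiv), toluene, 0 °C to rt
Reagents that add atoms: none
Why: Dehydrogenative aromatisation by DDQ, in which hydride is taken from a doubly allylic CH2 group of the cyclohexa-1,4-diene to give a silyloxy-stabilised cyclohexadienyl cation that loses a proton, the gain in aromaticity making this much faster than attack on C2–H, the MOM acetals or ring A.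

Step 10
Reactants: 15 (2S)-2-[3,4-bis(triethylsilyloxy)phenyl]-5,7-bis(methoxymethoxy)-6-(2-methylbut-3-en-2-yl)chroman-4-one
Product: 16 (2S)-2-(3,4-dihydroxyphenyl)-5,7-dihydroxy-6-(2-methylbut-3-en-2-yl)chroman-4-one (CNP0158442.1)
Conditions: 3 M aq. HCl/MeOH (1:4), 40 °C, argon
Reagents that add atoms: none
Why: Acid-catalysed cleavage of the two MOM acetals and solvolysis of the two aryl silyl ethers in one operation, under which the flavanone C2 centre should keep its configuration (racemisation needs an enolate) and the monosubstituted alkene of the dimethylallyl group should not be protonated.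

Compound list
1 | 5,7-dihydroxy-4H-chromen-4-one | O=c1ccoc2cc(O)cc(O)c12 | starting material
2 | 5-hydroxy-7-(methoxymethoxy)-4H-chromen-4-one | O=c1ccoc2cc(OCOC)cc(O)c12 | intermediate
3 | 3-methylbut-2-enyl bromide | CC(C)=CCBr | starting material
4 | 7-(methoxymethoxy)-5-[(3-methylbut-2-en-1-yl)oxy]-4H-chromen-4-one | O=c1ccoc2cc(OCOC)cc(OCC=C(C)C)c12 | intermediate
5 | 5-hydroxy-7-(methoxymethoxy)-6-(2-methylbut-3-en-2-yl)-4H-chromen-4-one | O=c1ccoc2cc(OCOC)c(C(C)(C)C=C)c(O)c12 | intermediate
6 | 5,7-bis(methoxymethoxy)-6-(2-methylbut-3-en-2-yl)-4H-chromen-4-one | O=c1ccoc2cc(OCOC)c(C(C)(C)C=C)c(OCOC)c12 | intermediate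
7 | ethynyltrimethylsilane | C#C[Si](C)(C)C | starting material
8 | 4-[(tert-butyldimethylsilyl)oxy]-5,7-bis(methoxymethoxy)-6-(2-methylbut-3-en-2-yl)chromenylium trifluoromethanesulfonate | C=CC(C)(C)c1c(OCOC)cc2[o+]ccc(O[Si](C)(C)C(C)(C)C)c2c1OCOC.[O-]S(=O)(=O)C(F)(F)F | intermediate
9 | (2S)-4-[(tert-butyldimethylsilyl)oxy]-5,7-bis(methoxymethoxy)-6-(2-methylbut-3-en-2-yl)-2-[(trimethylsilyl)ethynyl]-2H-chromene | C=CC(C)(C)c1c(OCOC)cc2c(c1OCOC)C(O[Si](C)(C)C(C)(C)C)=C[C@@H](C#C[Si](C)(C)C)O2 | intermediate
10 | (2S)-5,7-bis(methoxymethoxy)-6-(2-methylbut-3-en-2-yl)-2-[(trimethylsilyl)ethynyl]chroman-4-one | C=CC(C)(C)c1c(OCOC)cc2c(c1OCOC)C(=O)C[C@@H](C#C[Si](C)(C)C)O2 | intermediate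
11 | (2S)-2-ethynyl-5,7-bis(methoxymethoxy)-6-(2-methylbut-3-en-2-yl)chroman-4-one | C=CC(C)(C)c1c(OCOC)cc2c(c1OCOC)C(=O)C[C@@H](C#C)O2 | intermediate
12 | butane-2,3-dione | CC(=O)C(C)=O | starting material
13 | 2,3-bis(triethylsilyloxy)buta-1,3-diene | C=C(O[Si](CC)(CC)CC)C(=C)O[Si](CC)(CC)CC | intermediate
14 | (2S)-2-[4,5-bis(triethylsilyloxy)cyclohexa-1,4-dien-1-yl]-5,7-bis(methoxymethoxy)-6-(2-methylbut-3-en-2-yl)chroman-4-one | C=CC(C)(C)c1c(OCOC)cc2c(c1OCOC)C(=O)C[C@@H](C1=CCC(O[Si](CC)(CC)CC)=C(O[Si](CC)(CC)CC)C1)O2 | intermediate
15 | (2S)-2-[3,4-bis(triethylsilyloxy)phenyl]-5,7-bis(methoxymethoxy)-6-(2-methylbut-3-en-2-yl)chroman-4-one | C=CC(C)(C)c1c(OCOC)cc2c(c1OCOC)C(=O)C[C@@H](c1ccc(O[Si](CC)(CC)CC)c(O[Si](CC)(CC)CC)c1)O2 | intermediate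
16 | (2S)-2-(3,4-dihydroxyphenyl)-5,7-dihydroxy-6-(2-methylbut-3-en-2-yl)chroman-4-one | C=CC(C)(C)c1c(O)cc2c(c1O)C(=O)C[C@@H](c1ccc(O)c(O)c1)O2 | target

Total step count: 10. Longest linear sequence: 9 steps (steps 1 to 6 and 8 to 10, from compound 1); step 7 is a one-step side branch.

Steps most likely to fail

1. Step 8. The low-valent cobalt may be diverted into cyclotrimerisation of the alkyne or into cleavage of the propargylic C2–O bond, or the zinc Lewis acid may strip the silyl enol ethers before the cycloaddition takes place. The fallback sets out from 6 and comes back at 16, and brings ring B in intact as an aryl nucleophile. Commercial 4-bromobenzene-1,2-diol would be protected with MOMCl and iPr2NEt to give 4-bromo-1,2-bis(methoxymethoxy)benzene F1. Bromine–lithium exchange (n-BuLi, THF, −78 °C), B(OiPr)3 and a mild aqueous work-up would give [3,4-bis(methoxymethoxy)phenyl]boronic acid F2. Rhodium-catalysed enantioselective conjugate addition of F2 to chromone 6 ([Rh(OH)(cod)]2 with an electron-poor atropisomeric bisphosphine of the MeO-BIPHEP family, the antipode that delivers the aryl group to the Re face of C2, aqueous toluene, rt) should then give (2S)-2-[3,4-bis(methoxymethoxy)phenyl]-5,7-bis(methoxymethoxy)-6-(2-methylbut-3-en-2-yl)chroman-4-one F3. The conditions of step 10 would convert F3 into 16.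

2. Step 5. Facial selectivity may be poor, or the addition slow, because the C5 substituent crowds the silyloxy group of the benzopyrylium ion and the ring is electron-rich. The fallback sets out from 6 and comes back at 10, and replaces asymmetric catalysis by resolution. The same silyl triflate activation with CuI and iPr2NEt but without the chiral ligand should give racemic 5,7-bis(methoxymethoxy)-6-(2-methylbut-3-en-2-yl)-2-[(trimethylsilyl)ethynyl]chroman-4-one F4. Preparative chromatography on a polysaccharide chiral stationary phase would separate it into 10 and the (2R)-enantiomer F5, and F5 could be returned to F4 with DBU through reversible opening and closure of ring C.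

3. Step 3. The allyl group may migrate on to C8 by a second [3,3] shift through the dienone tautomer held on the Lewis acid, or the freed C5 phenol may add to the vinyl group. The fallback sets out from 4 and comes back at 5, and replaces catalysis by kinetic capture of the phenol. Uncatalysed thermal rearrangement of 4 in N,N-diethylaniline at 185 °C in the presence of Ac2O and NaOAc should acylate the phenol as soon as it forms and give 7-(methoxymethoxy)-6-(2-methylbut-3-en-2-yl)-4-oxo-4H-chromen-5-yl acetate F6, which can no longer return to the dienone. Brief methanolysis (K2CO3, MeOH, 0 °C) would then release 5.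

Further compounds
F1 | step 8 | 4-bromo-1,2-bis(methoxymethoxy)benzene | COCOc1ccc(Br)cc1OCOC
F2 | step 8 | [3,4-bis(methoxymethoxy)phenyl]boronic acid | COCOc1ccc(B(O)O)cc1OCOC
F3 | step 8 | (2S)-2-[3,4-bis(methoxymethoxy)phenyl]-5,7-bis(methoxymethoxy)-6-(2-methylbut-3-en-2-yl)chroman-4-one | C=CC(C)(C)c1c(OCOC)cc2c(c1OCOC)C(=O)C[C@@H](c1ccc(OCOC)c(OCOC)c1)O2
F4 | step 5 | rac-5,7-bis(methoxymethoxy)-6-(2-methylbut-3-en-2-yl)-2-[(trimethylsilyl)ethynyl]chroman-4-one | C=CC(C)(C)c1c(OCOC)cc2c(c1OCOC)C(=O)CC(C#C[Si](C)(C)C)O2
F5 | step 5 | (2R)-5,7-bis(methoxymethoxy)-6-(2-methylbut-3-en-2-yl)-2-[(trimethylsilyl)ethynyl]chroman-4-one | C=CC(C)(C)c1c(OCOC)cc2c(c1OCOC)C(=O)C[C@H](C#C[Si](C)(C)C)O2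
F6 | step 3 | 7-(methoxymethoxy)-6-(2-methylbut-3-en-2-yl)-4-oxo-4H-chromen-5-yl acetate | CC(=O)Oc1c(C(C)(C)C=C)c(OCOC)cc2occc(=O)c12
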